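## The problem

The target, 2-[(3S,4S,6R)-6-[(2R,3E,6S,7E)-2,6-dimethyl-8-phenylocta-3,7-dien-1-yl]-4,6-dimethyl-1,2-dioxan-3-yl]acetic acid (33), is numbered here from the carboxyl carbon C1 to the benzylic alkene carbon C14, so the ring is O1–O2–C3–C4–C5–C6. C3 carries the acetic acid arm (C1–C2), C4 a methyl group, and C6 a methyl group and the chain C7–C14, which holds the E-C9=C10 alkene, the E-styrene C13=C14 and two isolated methyl-bearing centres, C8 and C12. Of the five stereocentres, C3 sits next to C4 and can be set from it through the ring conformation (the C2 arm, the C4 methyl and the C7 arm are all cis), whereas C8 and C12 are too remote to be relayed and must each come from its own source. C6 is the hard centre: a fully substituted peroxide carbon whose methyl group and two methylene arms (C5, C7) differ so little that neither a reagent nor a neighbouring centre can be relied on to distinguish its faces. Once the O–O bond is in place, aluminium hydrides, low-valent metals, hydrogenation and free phosphines are excluded; the C3–O2 bond is β to the C1 carbonyl, so an ester enolate opens the ring by elimination; the tertiary C6–O1 bond ionises under strong acid; and the chain alkenes, the styrene above all, are better hydrogen-atom acceptors than any alkene used to build the peroxide, so they must arrive after it. The feature that allows a late, convergent union is the E-C9=C10 double bond: it has the α-branched C8 on the ring side and the unbranched methylene C11 on the styryl side, the pattern for which the Julia–Kocienski olefination is reliably E-selective, and cutting it separates the dioxane half C1–C9 (four stereocentres) from the styryl half C10–C14 (one).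

## Retrosynthesis

**C1 carboxyl.** Acid 33 is traced back to its methyl ester 31. A free acid would consume the carbanion of the olefination, and the methyl ester is the smallest mask. The forward step is a saponification that must be cold and brief because of the β-peroxy ester.

**C9=C10.** Ester 31 is cut at C9=C10 into aldehyde 18 (C1–C9) and sulfone 28 (C10–C14).
- Cutting the styrene C13=C14 instead would leave all five stereocentres in one fragment.
- Cutting C10–C11 or C11–C12 would call for organometallic sp3 couplings next to a peroxide.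
- The chosen cut puts the electrophile (aldehyde) on the fragile half and the carbanion on the robust half.
- The forward reaction must give the E alkene without a reducing agent and with only brief exposure of 18 to base.

**Sulfone 28 and C12.** Sulfone 28 comes from alcohol 24 through sulfide 26 (C–S bond, then oxidation at sulfur). Alcohol 24 comes from ester 23, in which the C11–C12 bond is cut by a Johnson–Claisen transform back to (R)-allylic alcohol 21. This one rearrangement makes both the C12 centre and the E-styrene, where an alkylation route would need a separate olefination. Alcohol 21 comes from racemic 20 by kinetic resolution, and 20 from (E)-but-2-enal 19 and a phenyl Grignard reagent.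

**C2–C3.** Aldehyde 18 is simplified through alcohol 17 and silyl ether 16 to peroxyacetal 14 by cutting C2–C3. Forward, the peroxycarbenium ion 15 is captured by a silyl ketene acetal. The neighbouring option, closing O2–C3 last by conjugate addition of a C6 hydroperoxide onto an enoate, would place the C2 arm equatorial and trans to the C4 methyl under equilibrating conditions. The target has it axial and cis, which is what kinetic axial attack on the cation should give. Precursor 14 lacks C1–C2, and its C3 configuration is irrelevant.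

**O2–C3 and O1–C6.** Peroxyacetal 14 is opened at O2–C3 to silylperoxy aldehyde 11 (via 12 and 13). Its alcohol 10 is cut at O1–C6 to the 1,1-disubstituted alkene 9, the forward step being cobalt-mediated silylperoxidation. This cut gives up control of C6, since the tertiary radical has two near-identical arms. What speaks for it is its reliability and tolerance of functional groups and the easy access to 9. The C6 epimers are separated once the ring carries all its substituents (step 8).

**Carbon skeleton of 9.** Alcohol 9 comes from imide 8. Cutting C6–C7 (Negishi coupling) gives vinyl bromide 6 and alkylzinc 7, the latter made from bromide 2, the silyl ether of commercial bromohydrin 1 (source of C8). Cutting C4–C5 in 6 (auxiliary-controlled alkylation) gives propanoyl oxazolidinone 3 and 2,3-dibromopropene 4. Joining two chiral three-carbon units through a ketone and methylenating it would be longer; here the dibromide supplies C5, C6 and the future C6 methyl in one reagent.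

## Roads not taken

**Alternative 1:** Both ring C–O bonds (O2–C3 and O1–C6) are cut at once, leading to (5S)-1,5-dimethylcyclohexa-1,3-diene A1. Forward, singlet oxygen adds across the diene termini to give the bicyclic endoperoxide A2, and the C2=C7 etheno bridge is then cleaved to the dialdehyde A3.
- Merits: the cycloaddition is suprafacial, so the cis relation of the C3 and C6 carbon arms is built in. Attack anti to the C4 methyl would also fix C6 relative to C4, which the chosen plan cannot do.
- Weak points: A1 is volatile and can scramble its only stereocentre by 1,5-hydrogen shifts. A single methyl group is a weak facial director for so small a reagent, and the ene reaction competes. In A3 both C2 and C7 are α-peroxy aldehyde carbons that must be told apart; C2 needs one more carbon, and C7 must be joined to C8 while creating the C8 centre next to a neopentyl peroxide carbon without any reduction.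
- Comparison: this road is better at the C3/C6 relationship and potentially at C6. The chosen plan sets against it that C4, C8 and C12 come from dependable sources and that the ring is closed with all nine carbons of the core already in place.

**Alternative 2:** The O1–C6 bond is cut from the C3 side, leading to the unsaturated hydroperoxide A4. Forward, Hg(OAc)2 activates the C6=C7 alkene, the C3 hydroperoxide adds at C6 (6-exo), and NaBH4 replaces mercury at C7 by hydrogen to give dioxane A5.
- Merits: in a chair transition state with the C4 methyl equatorial, the bulky mercurated C7 carbon should also be equatorial, which gives the correct C6 configuration. C3 is fixed beforehand.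
- Weak points: the secondary hydroperoxide of A4 must be introduced by displacement with hydrogen peroxide at a β-branched carbon, where elimination competes. The trisubstituted alkene next to C8 needs its own assembly. Demercuration passes through a β-peroxyalkyl radical that can close to an epoxide. A stoichiometric mercury salt is used, and C1 arrives as a silyl ether that still needs two oxidations.
- Comparison: this road has a real handle on C6 and is better there. The chosen plan offers a C3 centre made by C–C bond formation on a peroxycarbenium ion, no mercury, and C1 at the right oxidation level. Its price is half the material at C6.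

**Alternative 3:** The C6–CH3 bond is cut. The ring is first assembled as the bis-peroxyketal A7 from hydrogen peroxide and keto aldehyde A6. Forward, TMSOTf ionises the tertiary C6 methoxy group and Me2Zn delivers methyl to the peroxycarbenium ion to give A8.
- Merits: the ring forms from hydrogen peroxide under equilibrating conditions. Axial delivery of the small methyl group would set C6 by the same stereoelectronic logic the chosen plan uses at C3. A8 is a single stereoisomer of peroxyacetal 14, so it would enter step 8 of the chosen route without the loss at C6.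
- Weak points: methyl transfer from an organozinc to a tertiary peroxycarbenium ion has no close precedent. The cation can fragment by alkyl migration to oxygen, Me2Zn may attack the O–O bond, and ionisation must be selective for C6 over C3.
- Comparison: if the methylation worked, this road would be superior at C6 and equal elsewhere. The chosen plan sets against it that every bond-forming step belongs to an established reaction class.

Key step: step 17

Remark on the chemistry: hydrogen-atom transfer to the 1,1-disubstituted alkene of 9 gives a tertiary radical with two near-identical methylene arms, so step 5 is assumed to form both C6 epimers in comparable amounts; compounds 10–15 are therefore C6 epimer pairs and the (6R) series is isolated in step 8.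

## Route

Step 1
Reactants: 1 (2S)-3-bromo-2-methylpropan-1-ol
Product: 2 [(2S)-3-bromo-2-methylpropoxy](tert-butyl)diphenylsilane
Conditions: t-BuPh2SiCl, imidazole, CH2Cl2, 0 °C → rt
Reagents that add atoms: tert-butyl(chloro)diphenylsilane, CC(C)(C)[Si](Cl)(c1ccccc1)c1ccccc1
Why: Silyl ether formation at the primary alcohol; this silyl group should survive acidic methanol (step 7) and TiCl4 (step 8) and leave under acidic fluoride (step 9). C8 is bought with the bromohydrin and is not touched.

Step 2
Reactants: 3 (4R)-4-benzyl-3-propanoyl-1,3-oxazolidin-2-one; 4 2,3-dibromoprop-1-ene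
Product: 6 (4R)-4-benzyl-3-[(2S)-4-bromo-2-methylpent-4-enoyl]-1,3-oxazolidin-2-one, via sodium enolate 5 (not isolated)
Conditions: NaN(SiMe3)2, THF, −78 °C; then 4, −78 → −40 °C
Reagents that add atoms: none
Why: Evans asymmetric alkylation: the chelated Z-enolate is attacked on the face away from the benzyl group, which sets C4 as S. Only the allylic bromide of 4 reacts, leaving the vinyl bromide for step 3.

Step 3
Reactants: 2 [(2S)-3-bromo-2-methylpropoxy](tert-butyl)diphenylsilane; 6 (4R)-4-benzyl-3-[(2S)-4-bromo-2-methylpent-4-enoyl]-1,3-oxazolidin-2-one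
Product: 8 (4R)-4-benzyl-3-[(2S,6R)-7-{[tert-butyl(diphenyl)silyl]oxy}-2,6-dimethyl-4-methylideneheptanoyl]-1,3-oxazolidin-2-one, via alkylzinc bromide 7 (not isolated)
Conditions: 2, Zn dust, I2 (cat.), DMA, 70 °C; then 6, Pd(PPh3)4 (5 mol%), THF, 50 °C
Reagents that add atoms: none
Why: Negishi coupling of a primary alkylzinc with a vinyl bromide forms C6–C7. The neutral conditions should spare the imide and its α-centre; no stereocentre is formed.

Step 4
Reactants: 8 (4R)-4-benzyl-3-[(2S,6R)-7-{[tert-butyl(diphenyl)silyl]oxy}-2,6-dimethyl-4-methylideneheptanoyl]-1,3-oxazolidin-2-one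
Product: 9 (2S,6R)-7-{[tert-butyl(diphenyl)silyl]oxy}-2,6-dimethyl-4-methylideneheptan-1-ol
Conditions: LiBH4, MeOH (1 equiv), Et2O, 0 °C
Reagents that add atoms: none
Why: Reductive cleavage of the N-acyl oxazolidinone gives the primary alcohol and returns the auxiliary. C4 is not enolised under these conditions.

Step 5
Reactants: 9 (2S,6R)-7-{[tert-butyl(diphenyl)silyl]oxy}-2,6-dimethyl-4-methylideneheptan-1-ol
Product: 10 (2S,4RS,6R)-7-{[tert-butyl(diphenyl)silyl]oxy}-2,4,6-trimethyl-4-[(triethylsilyl)peroxy]heptan-1-ol (both C4 epimers; heptane C4 is C6 of the target)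
Conditions: Co(acac)2 (10 mol%), Et3SiH, O2 (1 atm), EtOH, rt
Reagents that add atoms: dioxygen, O=O; triethylsilane, CC[SiH](CC)CC
Why: Mukaiyama–Isayama silylperoxidation: a cobalt hydride transfers hydrogen to the methylidene carbon, and the tertiary C6 radical is trapped by O2 and silylated. The radical has two near-identical arms, so C6 is formed without control.

Step 6
Reactants: 10 (2S,4RS,6R)-7-{[tert-butyl(diphenyl)silyl]oxy}-2,4,6-trimethyl-4-[(triethylsilyl)peroxy]heptan-1-ol
Product: 11 (2S,4RS,6R)-7-{[tert-butyl(diphenyl)silyl]oxy}-2,4,6-trimethyl-4-[(triethylsilyl)peroxy]heptanal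
Conditions: Dess–Martin periodinane, NaHCO3, CH2Cl2, 0 °C → rt
Reagents that add atoms: none
Why: Dess–Martin oxidation of the primary alcohol; the silyl peroxide is inert to the periodinane, and the bicarbonate buffer protects the C4 α-centre.

Step 7
Reactants: 11 (2S,4RS,6R)-7-{[tert-butyl(diphenyl)silyl]oxy}-2,4,6-trimethyl-4-[(triethylsilyl)peroxy]heptanal
Product: 14 tert-butyl{(2R)-3-[(4S)-3-methoxy-4,6-dimethyl-1,2-dioxan-6-yl]-2-methylpropoxy}diphenylsilane (epimers at C3 and C6), via hydroperoxy aldehyde 12 (not isolated), via 1,2-dioxan-3-ol 13 (not isolated)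
Conditions: camphorsulfonic acid (10 mol%), MeOH, 0 °C → rt
Reagents that add atoms: methanol, CO
Why: Acid methanolysis frees the hydroperoxide, which adds to the C3 aldehyde in a six-membered ring closure helped by the fully substituted C6. Acetal exchange then gives the methyl peroxyacetal; the C3 configuration is irrelevant because C3 is ionised in step 8.

Step 8
Reactants: 14 tert-butyl{(2R)-3-[(4S)-3-methoxy-4,6-dimethyl-1,2-dioxan-6-yl]-2-methylpropoxy}diphenylsilane
Product: 16 methyl 2-[(3S,4S,6R)-6-[(2R)-3-{[tert-butyl(diphenyl)silyl]oxy}-2-methylpropyl]-4,6-dimethyl-1,2-dioxan-3-yl]acetate, via peroxycarbenium ion 15 (not isolated)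
Conditions: TiCl4 (1.1 equiv), CH2=C(OMe)OSiMe2t-Bu (2.5 equiv), CH2Cl2, −78 °C; chromatographic removal of the C6 epimer
Reagents that add atoms: tert-butyl[(1-methoxyethenyl)oxy]dimethylsilane, C=C(OC)O[Si](C)(C)C(C)(C)C
Why: Lewis acid-mediated substitution of a 3-alkoxy-1,2-dioxane by a silyl ketene acetal through the peroxycarbenium ion. The fully substituted C6 holds the half-chair with the C4 methyl pseudo-equatorial, and axial attack through a chair-like transition state should place the C2 arm cis to the C4 methyl (3S). Both C6 epimers should react alike, and the (6R) isomer is isolated here.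

Step 9
Reactants: 16 methyl 2-[(3S,4S,6R)-6-[(2R)-3-{[tert-butyl(diphenyl)silyl]oxy}-2-methylpropyl]-4,6-dimethyl-1,2-dioxan-3-yl]acetate
Product: 17 methyl 2-[(3S,4S,6R)-6-[(2R)-3-hydroxy-2-methylpropyl]-4,6-dimethyl-1,2-dioxan-3-yl]acetate
Conditions: HF·pyridine, pyridine, THF, 0 °C → rt
Reagents that add atoms: none
Why: Fluoride cleavage of the silyl ether under acidic conditions, so the β-peroxy ester never meets basic fluoride.

Step 10
Reactants: 17 methyl 2-[(3S,4S,6R)-6-[(2R)-3-hydroxy-2-methylpropyl]-4,6-dimethyl-1,2-dioxan-3-yl]acetate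
Product: 18 methyl 2-[(3S,4S,6S)-4,6-dimethyl-6-[(2R)-2-methyl-3-oxopropyl]-1,2-dioxan-3-yl]acetate
Conditions: Dess–Martin periodinane, NaHCO3, CH2Cl2, 0 °C
Reagents that add atoms: none
Why: Dess–Martin oxidation, which leaves the peroxide alone; the aldehyde is used at once to protect C8. The C6 descriptor changes to S only because the aldehyde changes the ranking of the arms, not the geometry.

Step 11
Reactants: 19 (2E)-but-2-enal
Product: 20 rac-(2E)-1-phenylbut-2-en-1-ol
Conditions: PhMgBr, THF, −78 → 0 °C; aq. NH4Cl
Reagents that add atoms: phenylmagnesium bromide, Br[Mg]c1ccccc1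
Why: 1,2-Addition of an aryl Grignard reagent to an enal; the E geometry is retained.

Step 12
Reactants: 20 rac-(2E)-1-phenylbut-2-en-1-ol
Product: 21 (1R,2E)-1-phenylbut-2-en-1-ol
Conditions: Ti(OiPr)4 (10 mol%), D-(−)-diisopropyl tartrate (15 mol%), t-BuOOH (0.6 equiv), 4 Å molecular sieves, CH2Cl2, −20 °C
Reagents that add atoms: none
Why: Sharpless kinetic resolution: with D-(−)-tartrate the (S)-alcohol should be epoxidised much faster, so the (R)-alcohol is recovered at a little over half conversion. The sense follows from the face rule for tartrate-directed epoxidation of secondary E-allylic alcohols.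

Step 13
Reactants: 21 (1R,2E)-1-phenylbut-2-en-1-ol
Product: 23 ethyl (3S,4E)-3-methyl-5-phenylpent-4-enoate, via ketene acetal 22 (not isolated)
Conditions: MeC(OEt)3, EtCO2H (cat.), 135 °C, EtOH distilled off
Reagents that add atoms: triethyl orthoacetate, CCOC(C)(OCC)OCC
Why: Johnson–Claisen rearrangement through a chair transition state with the phenyl group equatorial. The C11–C12 bond forms on the face from which the C–O bond leaves, which should transfer the carbinol configuration to C12 (S) and give the E-styrene.

Step 14
Reactants: 23 ethyl (3S,4E)-3-methyl-5-phenylpent-4-enoate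
Product: 24 (3S,4E)-3-methyl-5-phenylpent-4-en-1-ol
Conditions: LiAlH4, Et2O, 0 °C
Reagents that add atoms: none
Why: Hydride reduction of the ester; the unconjugated styrene and C12 are not affected.

Step 15
Reactants: 24 (3S,4E)-3-methyl-5-phenylpent-4-en-1-ol; 25 1-phenyl-1H-tetrazole-5-thiol
Product: 26 5-{[(3S,4E)-3-methyl-5-phenylpent-4-en-1-yl]sulfanyl}-1-phenyl-1H-tetrazole
Conditions: PPh3, DIAD, THF, 0 °C → rt
Reagents that add atoms: none
Why: Mitsunobu thioetherification of a primary alcohol with the acidic tetrazole thiol; C12 is two carbons away and is not involved.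

Step 16
Reactants: 26 5-{[(3S,4E)-3-methyl-5-phenylpent-4-en-1-yl]sulfanyl}-1-phenyl-1H-tetrazole
Product: 28 5-{[(3S,4E)-3-methyl-5-phenylpent-4-en-1-yl]sulfonyl}-1-phenyl-1H-tetrazole, via sulfoxide 27 (not isolated)
Conditions: H2O2 (30% aq.), (NH4)6Mo7O24·4H2O (10 mol%), EtOH, 0 °C → rt
Reagents that add atoms: hydrogen peroxide, OO
Why: Molybdate-catalysed oxidation of sulfide to sulfone; peroxomolybdate should oxidise sulfur much faster than it epoxidises the styrene.

Step 17
Reactants: 28 5-{[(3S,4E)-3-methyl-5-phenylpent-4-en-1-yl]sulfonyl}-1-phenyl-1H-tetrazole; 18 methyl 2-[(3S,4S,6S)-4,6-dimethyl-6-[(2R)-2-methyl-3-oxopropyl]-1,2-dioxan-3-yl]acetate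
Product: 31 methyl 2-[(3S,4S,6R)-6-[(2R,3E,6S,7E)-2,6-dimethyl-8-phenylocta-3,7-dien-1-yl]-4,6-dimethyl-1,2-dioxan-3-yl]acetate, via potassium sulfonyl carbanion 29 (not isolated), via alkoxide adduct 30 (not isolated)
Conditions: 28 (1.3 equiv), KN(SiMe3)2 (1.2 equiv), DME, −60 °C, 20 min; then 18, −60 °C → rt; aq. NH4Cl
Reagents that add atoms: none
Why: Julia–Kocienski olefination, the closest known reaction type being the union of metallated alkyl 1-phenyltetrazol-5-yl sulfones with α-branched aldehydes. KN(SiMe3)2 removes a C10 proton of 28 to give carbanion 29, which adds to the C9 carbonyl of 18; the alkoxide of adduct 30 attacks the tetrazole carbon (Smiles rearrangement), and loss of SO2 and the tetrazolonate leaves the C9=C10 double bond. No ring is closed and no stereocentre is created; the step must give the E alkene and leave C8, the O–O bond and the β-peroxy ester untouched. E selectivity is expected because potassium in DME favours an open transition state and the anti adduct when an unbranched sulfone meets an α-branched aldehyde, and the anti adduct collapses stereospecifically to the E alkene. The peroxide should survive because no electron donor, phosphine or low-valent metal is present. Sulfone 28 is kept in slight excess over the base and is fully metallated before 18 is added, so neither the C2 protons of the ester nor the C8 proton of the aldehyde meets amide base; addition of the carbanion to the aldehyde at −60 °C should outrun proton transfer from either site.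

Step 18
Reactants: 31 methyl 2-[(3S,4S,6R)-6-[(2R,3E,6S,7E)-2,6-dimethyl-8-phenylocta-3,7-dien-1-yl]-4,6-dimethyl-1,2-dioxan-3-yl]acetate
Product: 33 2-[(3S,4S,6R)-6-[(2R,3E,6S,7E)-2,6-dimethyl-8-phenylocta-3,7-dien-1-yl]-4,6-dimethyl-1,2-dioxan-3-yl]acetic acid, via lithium carboxylate 32 (not isolated)
Conditions: LiOH·H2O, THF/H2O (3:1), 0 °C; then 1 M HCl to pH 3
Reagents that add atoms: lithium hydroxide, [Li+].[OH-]
Why: Saponification of a methyl ester by acyl substitution. Hydroxide attack at the carbonyl should outrun deprotonation at C2 at 0 °C, and the carboxylate formed can no longer eliminate the C3 peroxide oxygen.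

## Compound list

1 | (2S)-3-bromo-2-methylpropan-1-ol | OC[C@H](C)CBr | starting material
2 | [(2S)-3-bromo-2-methylpropoxy](tert-butyl)diphenylsilane | CC(C)(C)[Si](c1ccccc1)(c1ccccc1)OC[C@H](C)CBr | intermediate
3 | (4R)-4-benzyl-3-propanoyl-1,3-oxazolidin-2-one | CCC(=O)N1[C@H](Cc2ccccc2)COC1=O | starting material
4 | 2,3-dibromoprop-1-ene | C=C(Br)CBr | starting material
5 | sodium (1Z)-1-[(4R)-4-benzyl-2-oxo-1,3-oxazolidin-3-yl]prop-1-en-1-olate | C/C=C(\[O-])N1[C@H](Cc2ccccc2)COC1=O.[Na+] | intermediate
6 | (4R)-4-benzyl-3-[(2S)-4-bromo-2-methylpent-4-enoyl]-1,3-oxazolidin-2-one | C=C(Br)C[C@H](C)C(=O)N1[C@H](Cc2ccccc2)COC1=O | intermediate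
7 | bromo[(2S)-3-{[tert-butyl(diphenyl)silyl]oxy}-2-methylpropyl]zinc | CC(C)(C)[Si](c1ccccc1)(c1ccccc1)OC[C@H](C)C[Zn]Br | intermediate
8 | (4R)-4-benzyl-3-[(2S,6R)-7-{[tert-butyl(diphenyl)silyl]oxy}-2,6-dimethyl-4-methylideneheptanoyl]-1,3-oxazolidin-2-one | CC(C)(C)[Si](c1ccccc1)(c1ccccc1)OC[C@H](C)CC(=C)C[C@H](C)C(=O)N1[C@H](Cc2ccccc2)COC1=O | intermediate
9 | (2S,6R)-7-{[tert-butyl(diphenyl)silyl]oxy}-2,6-dimethyl-4-methylideneheptan-1-ol | CC(C)(C)[Si](c1ccccc1)(c1ccccc1)OC[C@H](C)CC(=C)C[C@H](C)CO | intermediate
10 | (2S,4RS,6R)-7-{[tert-butyl(diphenyl)silyl]oxy}-2,4,6-trimethyl-4-[(triethylsilyl)peroxy]heptan-1-ol (both C4 epimers) | CC(C)(C)[Si](c1ccccc1)(c1ccccc1)OC[C@H](C)CC(C)(OO[Si](CC)(CC)CC)C[C@H](C)CO | intermediate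
11 | (2S,4RS,6R)-7-{[tert-butyl(diphenyl)silyl]oxy}-2,4,6-trimethyl-4-[(triethylsilyl)peroxy]heptanal (both C4 epimers) | CC(C)(C)[Si](c1ccccc1)(c1ccccc1)OC[C@H](C)CC(C)(OO[Si](CC)(CC)CC)C[C@H](C)C=O | intermediate
12 | (2S,4RS,6R)-7-{[tert-butyl(diphenyl)silyl]oxy}-4-hydroperoxy-2,4,6-trimethylheptanal (both C4 epimers) | CC(C)(C)[Si](c1ccccc1)(c1ccccc1)OC[C@H](C)CC(C)(OO)C[C@H](C)C=O | intermediate
13 | (4S)-6-[(2R)-3-{[tert-butyl(diphenyl)silyl]oxy}-2-methylpropyl]-4,6-dimethyl-1,2-dioxan-3-ol (epimers at C3 and C6) | CC(C)(C)[Si](c1ccccc1)(c1ccccc1)OC[C@H](C)CC1(C)C[C@H](C)C(O)OO1 | intermediate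
14 | tert-butyl{(2R)-3-[(4S)-3-methoxy-4,6-dimethyl-1,2-dioxan-6-yl]-2-methylpropoxy}diphenylsilane (epimers at C3 and C6) | CC(C)(C)[Si](c1ccccc1)(c1ccccc1)OC[C@H](C)CC1(C)C[C@H](C)C(OC)OO1 | intermediate
15 | (4S)-6-[(2R)-3-{[tert-butyl(diphenyl)silyl]oxy}-2-methylpropyl]-4,6-dimethyl-1,2-dioxan-3-ylium (peroxycarbenium ion, both C6 epimers, chlorotitanate counter-ion) | CC(C)(C)[Si](c1ccccc1)(c1ccccc1)OC[C@H](C)CC1(C)C[C@H](C)C=[O+]O1 | intermediate
16 | methyl 2-[(3S,4S,6R)-6-[(2R)-3-{[tert-butyl(diphenyl)silyl]oxy}-2-methylpropyl]-4,6-dimethyl-1,2-dioxan-3-yl]acetate | CC(C)(C)[Si](c1ccccc1)(c1ccccc1)OC[C@H](C)C[C@]1(C)C[C@H](C)[C@H](CC(=O)OC)OO1 | intermediate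
17 | methyl 2-[(3S,4S,6R)-6-[(2R)-3-hydroxy-2-methylpropyl]-4,6-dimethyl-1,2-dioxan-3-yl]acetate | OC[C@H](C)C[C@]1(C)C[C@H](C)[C@H](CC(=O)OC)OO1 | intermediate
18 | methyl 2-[(3S,4S,6S)-4,6-dimethyl-6-[(2R)-2-methyl-3-oxopropyl]-1,2-dioxan-3-yl]acetate | O=C[C@H](C)C[C@]1(C)C[C@H](C)[C@H](CC(=O)OC)OO1 | intermediate
19 | (2E)-but-2-enal | C/C=C/C=O | starting material
20 | rac-(2E)-1-phenylbut-2-en-1-ol | C/C=C/C(O)c1ccccc1 | intermediate
21 | (1R,2E)-1-phenylbut-2-en-1-ol | C/C=C/[C@@H](O)c1ccccc1 | intermediate
22 | [(1R,2E)-1-[(1-ethoxyethenyl)oxy]but-2-en-1-yl]benzene | C/C=C/[C@@H](OC(=C)OCC)c1ccccc1 | intermediate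
23 | ethyl (3S,4E)-3-methyl-5-phenylpent-4-enoate | C[C@H](/C=C/c1ccccc1)CC(=O)OCC | intermediate
24 | (3S,4E)-3-methyl-5-phenylpent-4-en-1-ol | C[C@H](/C=C/c1ccccc1)CCO | intermediate
25 | 1-phenyl-1H-tetrazole-5-thiol | Sc1nnnn1-c1ccccc1 | starting material
26 | 5-{[(3S,4E)-3-methyl-5-phenylpent-4-en-1-yl]sulfanyl}-1-phenyl-1H-tetrazole | C[C@H](/C=C/c1ccccc1)CCSc1nnnn1-c1ccccc1 | intermediate
27 | 5-{[(3S,4E)-3-methyl-5-phenylpent-4-en-1-yl]sulfinyl}-1-phenyl-1H-tetrazole (both epimers at sulfur) | C[C@H](/C=C/c1ccccc1)CCS(=O)c1nnnn1-c1ccccc1 | intermediate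
28 | 5-{[(3S,4E)-3-methyl-5-phenylpent-4-en-1-yl]sulfonyl}-1-phenyl-1H-tetrazole | C[C@H](/C=C/c1ccccc1)CCS(=O)(=O)c1nnnn1-c1ccccc1 | intermediate
29 | potassium salt of the C10 carbanion of 28 | C[C@H](/C=C/c1ccccc1)C[CH-]S(=O)(=O)c1nnnn1-c1ccccc1.[K+] | intermediate
30 | potassium alkoxide from addition of C10 of 29 to C9 of 18 (β-alkoxy sulfone; C9 and C10 not defined) | C[C@H](/C=C/c1ccccc1)CC(C([O-])[C@H](C)C[C@]1(C)C[C@H](C)[C@H](CC(=O)OC)OO1)S(=O)(=O)c1nnnn1-c1ccccc1.[K+] | intermediate
31 | methyl 2-[(3S,4S,6R)-6-[(2R,3E,6S,7E)-2,6-dimethyl-8-phenylocta-3,7-dien-1-yl]-4,6-dimethyl-1,2-dioxan-3-yl]acetate | C[C@H](/C=C/c1ccccc1)C/C=C/[C@H](C)C[C@]1(C)C[C@H](C)[C@H](CC(=O)OC)OO1 | intermediate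
32 | lithium 2-[(3S,4S,6R)-6-[(2R,3E,6S,7E)-2,6-dimethyl-8-phenylocta-3,7-dien-1-yl]-4,6-dimethyl-1,2-dioxan-3-yl]acetate | C[C@H](/C=C/c1ccccc1)C/C=C/[C@H](C)C[C@]1(C)C[C@H](C)[C@H](CC(=O)[O-])OO1.[Li+] | intermediate
33 | 2-[(3S,4S,6R)-6-[(2R,3E,6S,7E)-2,6-dimethyl-8-phenylocta-3,7-dien-1-yl]-4,6-dimethyl-1,2-dioxan-3-yl]acetic acid | C[C@H](/C=C/c1ccccc1)C/C=C/[C@H](C)C[C@]1(C)C[C@H](C)[C@H](CC(=O)O)OO1 | target

## Step count and least certain steps

Total: 18 steps. Longest linear sequence: 11 steps (steps 1, 3–10, 17, 18 from 1; the same length from 3 and 4 through step 2). The sulfone branch from 19 takes six steps before the union.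

Origin of the stereocentres: C8 from 1; C4 in step 2; C6 in step 5 without control, the (6R) epimer being selected in step 8; C3 in step 8; C12 in step 13 from the alcohol resolved in step 12.

**Step 17 (key step).** The sulfonyl carbanion may act as a base instead of a nucleophile. Proton abstraction at C8 would epimerise the aldehyde, and abstraction at C2 would open the ring by elimination of the C3 peroxide oxygen; some erosion of E selectivity is also possible. The fallback forms the same C9=C10 bond by cross-metathesis, with no carbanion in the coupling. It sets out from 18 and 24 and returns at 31. Methylenation of 18 with Ph3P=CH2 at −78 °C gives the terminal alkene F1. Dess–Martin oxidation of 24 gives the aldehyde F2, and methylenation of F2 gives the diene F3. Cross-metathesis of F1 with excess F3 (second-generation Hoveyda–Grubbs catalyst, CH2Cl2, 40 °C) should give 31 with loss of ethene. The E preference would probably be lower than in the olefination, and the isomers would have to be separated.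

**Step 8.** Three things may go wrong. Attack on the peroxycarbenium ion may occur from both faces, through a twist-boat pathway that avoids the gauche contact with the C4 methyl, which erodes the 3,4-cis relationship. The Lewis acid may ionise the tertiary C6–O bond, leading to fragmentation. The C6 epimers inherited from step 5 may fail to separate; this is where the lack of control at C6 is paid for. The fallback changes the nucleophile class and offers different compounds for the separation. It sets out from 14 and returns at 16. Hosomi–Sakurai allylation of the peroxycarbenium ion (allyltrimethylsilane, TiCl4, CH2Cl2, −78 °C) gives the allyl dioxane F4, whose C6 epimers are separated at this stage. Ozonolysis (O3, CH2Cl2, −78 °C; Me2S) gives the aldehyde F5. Direct oxidative esterification (Oxone, MeOH) gives 16.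

**Step 13.** The benzylic and allylic alcohol may ionise under the hot acidic conditions before it rearranges, causing racemisation, allylic transposition or diene formation. The outcome also depends on the enantiomeric purity delivered by the resolution in step 12. The fallback sets C12 with the same auxiliary as C4 and needs neither resolution nor rearrangement. It sets out from 3 and returns at 24. Alkylation of sodium enolate 5 with tert-butyl bromoacetate gives the imide ester F6; attack anti to the benzyl group again gives the S configuration. LiBH4 reduces the imide selectively to the hydroxy ester F7. Dess–Martin oxidation gives the aldehyde F8. An E-selective Horner–Wadsworth–Emmons reaction with diethyl benzylphosphonate gives the styryl ester F9, and LiAlH4 reduction gives 24.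

**Step 18.** Hydroxide may deprotonate C2 faster than it attacks the ester carbonyl. The ring then opens by loss of the C3 peroxide oxygen (retro-oxa-Michael reaction), and re-addition would scramble C3. The fallback never makes the ester, so no hydroxide step is needed. It sets out from 14 and returns at 33. Peroxyacetal 14 is treated with TiCl4 and 1,1-bis(trimethylsilyloxy)ethene as in step 8, which gives the silyl ether acid F10 directly after aqueous work-up and separation of the C6 epimer. HF·pyridine gives the hydroxy acid F11, and Dess–Martin oxidation gives the aldehyde acid F12. The olefination of step 17 is then run with 2.2 equivalents of carbanion 29. The first equivalent converts F12 to its carboxylate, which has no acidic C2 proton, and acidification gives 33.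

## Further compounds

F1 | step 17 | methyl 2-[(3S,4S,6R)-4,6-dimethyl-6-[(2R)-2-methylbut-3-en-1-yl]-1,2-dioxan-3-yl]acetate | C=C[C@H](C)C[C@]1(C)C[C@H](C)[C@H](CC(=O)OC)OO1
F2 | step 17 | (3S,4E)-3-methyl-5-phenylpent-4-enal | C[C@H](/C=C/c1ccccc1)CC=O
F3 | step 17 | [(1E,3S)-3-methylhexa-1,5-dien-1-yl]benzene | C[C@H](/C=C/c1ccccc1)CC=C
F4 | step 8 | tert-butyl{(2R)-3-[(3S,4S,6R)-4,6-dimethyl-3-(prop-2-en-1-yl)-1,2-dioxan-6-yl]-2-methylpropoxy}diphenylsilane | CC(C)(C)[Si](c1ccccc1)(c1ccccc1)OC[C@H](C)C[C@]1(C)C[C@H](C)[C@H](CC=C)OO1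
F5 | step 8 | 2-[(3S,4S,6R)-6-[(2R)-3-{[tert-butyl(diphenyl)silyl]oxy}-2-methylpropyl]-4,6-dimethyl-1,2-dioxan-3-yl]acetaldehyde | CC(C)(C)[Si](c1ccccc1)(c1ccccc1)OC[C@H](C)C[C@]1(C)C[C@H](C)[C@H](CC=O)OO1
F6 | step 13 | tert-butyl (3S)-4-[(4R)-4-benzyl-2-oxo-1,3-oxazolidin-3-yl]-3-methyl-4-oxobutanoate | C[C@H](C(=O)N1[C@H](Cc2ccccc2)COC1=O)CC(=O)OC(C)(C)C
F7 | step 13 | tert-butyl (3S)-4-hydroxy-3-methylbutanoate | C[C@H](CO)CC(=O)OC(C)(C)C
F8 | step 13 | tert-butyl (3S)-3-methyl-4-oxobutanoate | C[C@H](C=O)CC(=O)OC(C)(C)C
F9 | step 13 | tert-butyl (3S,4E)-3-methyl-5-phenylpent-4-enoate | C[C@H](/C=C/c1ccccc1)CC(=O)OC(C)(C)C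
F10 | step 18 | 2-[(3S,4S,6R)-6-[(2R)-3-{[tert-butyl(diphenyl)silyl]oxy}-2-methylpropyl]-4,6-dimethyl-1,2-dioxan-3-yl]acetic acid | CC(C)(C)[Si](c1ccccc1)(c1ccccc1)OC[C@H](C)C[C@]1(C)C[C@H](C)[C@H](CC(=O)O)OO1
F11 | step 18 | 2-[(3S,4S,6R)-6-[(2R)-3-hydroxy-2-methylpropyl]-4,6-dimethyl-1,2-dioxan-3-yl]acetic acid | OC[C@H](C)C[C@]1(C)C[C@H](C)[C@H](CC(=O)O)OO1
F12 | step 18 | 2-[(3S,4S,6S)-4,6-dimethyl-6-[(2R)-2-methyl-3-oxopropyl]-1,2-dioxan-3-yl]acetic acid | O=C[C@H](C)C[C@]1(C)C[C@H](C)[C@H](CC(=O)O)OO1
A1 | alternative 1 | (5S)-1,5-dimethylcyclohexa-1,3-diene | CC1=CC=C[C@@H](C)C1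
A2 | alternative 1 | 1,8-dimethyl-2,3-dioxabicyclo[2.2.2]oct-5-ene with the C8 methyl syn to the C5=C6 bridge | C1=C[C@]2(C)C[C@H](C)[C@H]1OO2
A3 | alternative 1 | (3R,4S,6S)-4,6-dimethyl-1,2-dioxane-3,6-dicarbaldehyde | O=C[C@]1(C)C[C@H](C)[C@H](C=O)OO1
A4 | alternative 2 | (3S,4S,6E,8R)-1-{[tert-butyl(dimethyl)silyl]oxy}-9-{[tert-butyl(diphenyl)silyl]oxy}-4,6,8-trimethylnon-6-en-3-yl hydroperoxide | CC(C)(C)[Si](c1ccccc1)(c1ccccc1)OC[C@H](C)/C=C(\C)C[C@H](C)[C@H](CCO[Si](C)(C)C(C)(C)C)OO
A5 | alternative 2 | tert-butyl{2-[(3S,4S,6R)-6-[(2R)-3-{[tert-butyl(diphenyl)silyl]oxy}-2-methylpropyl]-4,6-dimethyl-1,2-dioxan-3-yl]ethoxy}dimethylsilane | CC(C)(C)[Si](c1ccccc1)(c1ccccc1)OC[C@H](C)C[C@]1(C)C[C@H](C)[C@H](CCO[Si](C)(C)C(C)(C)C)OO1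
A6 | alternative 3 | (2S,6R)-7-{[tert-butyl(diphenyl)silyl]oxy}-2,6-dimethyl-4-oxoheptanal | CC(C)(C)[Si](c1ccccc1)(c1ccccc1)OC[C@H](C)CC(=O)C[C@H](C)C=O
A7 | alternative 3 | tert-butyl{(2R)-3-[(4S)-3,6-dimethoxy-4-methyl-1,2-dioxan-6-yl]-2-methylpropoxy}diphenylsilane (epimers at C3 and C6) | CC(C)(C)[Si](c1ccccc1)(c1ccccc1)OC[C@H](C)CC1(OC)C[C@H](C)C(OC)OO1
A8 | alternative 3 | tert-butyl{(2R)-3-[(3R,4S,6R)-3-methoxy-4,6-dimethyl-1,2-dioxan-6-yl]-2-methylpropoxy}diphenylsilane | CC(C)(C)[Si](c1ccccc1)(c1ccccc1)OC[C@H](C)C[C@]1(C)C[C@H](C)[C@H](OC)OO1
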